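**Plan**

- Retrosynthesis: the two imide N–C(=O) bonds are cut first, then the two ring-to-carbonyl bonds of the cyclobutane, then one ring–aryl bond, and last the four-membered ring itself (ketene–styrene [2+2]).
- Forward: the cyclobutane is the only ring that is built (step 1). The second veratryl group is joined by substitution, both carbonyl carbons are installed in one operation, and the two lactam rings are attached intact at the end.
- Enabling feature: each carbonyl-bearing ring carbon (C2, C4) is cis to a veratryl group on a neighbouring ring carbon (C1 or C3), and a 4-alkylveratrole ring brominates ortho to its alkyl group. Each aryl ring can therefore carry a bromine that lets palladium reach the adjacent cis C–H bond and is lost in the process.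
- Stereochemistry: the trans-1,3-diaryl relationship comes from a cis-selective ketone reduction followed by an invertive cuprate displacement. The C2 and C4 configurations come from the cis geometry of the palladacycles. Later steps avoid base or run cold.

Key step: step 7

Remark: the target is achiral (centrosymmetric). "Alpha-truxillic arrangement" means aryl groups trans to each other, carbonyl groups trans to each other, and each carbonyl group cis to one neighbouring aryl group and trans to the other. The two chiral intermediates (4 and 15) are racemic, and the SMILES of 15 shows one enantiomer. In the plan and the Why lines the ring carbons are numbered so that C1 and C3 bear the aryl groups; the compound names use the usual numbering. Steps 7 and 10 each take up two molecules of a numbered reactant (13 and 14 in step 7, 19 in step 10); the second molecule is entered under "Reagents that add atoms". In step 6 two molecules of NBS deliver one bromine atom each.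

**Step 1**
Reactants: 1 3,4-dimethoxystyrene; 2 trichloroacetyl chloride
Product: 4 2,2-dichloro-3-(3,4-dimethoxyphenyl)cyclobutan-1-one (racemic), via dichloroketene 3 (not isolated)
Conditions: Zn–Cu couple, POCl3 (1.1 equiv), Et2O–DME, slow addition of 2, rt to reflux
Reagents that add atoms: none
Why: Zinc dechlorinates the acid chloride to dichloroketene, which should add to the electron-rich styrene in a thermal ketene–alkene [2+2] cycloaddition with its carbonyl carbon bonding to the terminal CH2, so that the aryl group ends at C3 of the cyclobutanone, while POCl3 ties up the zinc chloride that could polymerise the styrene.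

**Step 2**
Reactants: 4 2,2-dichloro-3-(3,4-dimethoxyphenyl)cyclobutan-1-one
Product: 5 3-(3,4-dimethoxyphenyl)cyclobutan-1-one
Conditions: Zn dust, AcOH, rt to 70 °C
Reagents that add atoms: none
Why: Zinc in acetic acid should remove both alpha-chlorine atoms by reductive dehalogenation of the alpha,alpha-dichloroketone without touching the ring or the carbonyl group.

**Step 3**
Reactants: 5 3-(3,4-dimethoxyphenyl)cyclobutan-1-one
Product: 6 cis-3-(3,4-dimethoxyphenyl)cyclobutan-1-ol
Conditions: NaBH4, THF–MeOH, −40 to 0 °C
Reagents that add atoms: none
Why: In the borohydride reduction of a 3-substituted cyclobutanone the hydride approaches the face opposite the 3-aryl group, so the hydroxyl group should end cis to the aryl group.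

**Step 4**
Reactants: 6 cis-3-(3,4-dimethoxyphenyl)cyclobutan-1-ol
Product: 7 cis-3-(3,4-dimethoxyphenyl)cyclobutyl 4-methylbenzenesulfonate
Conditions: TsCl, Et3N, DMAP (cat.), CH2Cl2, 0 °C to rt
Reagents that add atoms: 4-toluenesulfonyl chloride (TsCl), Cc1ccc(cc1)S(=O)(=O)Cl
Why: Tosylation takes place at oxygen, so the secondary alcohol becomes a leaving group with its cis configuration unchanged.

**Step 5**
Reactants: 7 cis-3-(3,4-dimethoxyphenyl)cyclobutyl 4-methylbenzenesulfonate; 8 4-bromo-1,2-dimethoxybenzene
Product: 11 trans-1,3-bis(3,4-dimethoxyphenyl)cyclobutane, via aryllithium 9 (not isolated), via lithium diarylcuprate 10 (not isolated)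
Conditions: 8, t-BuLi (2 equiv per bromide), Et2O, −78 °C; CuI (0.5 equiv per aryllithium), −40 to 0 °C; then 7, Et2O–THF, −20 °C to rt; aq. NH4Cl
Reagents that add atoms: none
Why: Bromine–lithium exchange and transmetalation give a Gilman cuprate, which should displace the secondary tosylate by SN2-type oxidative addition and reductive elimination with inversion at carbon, as lithium diarylcuprates do with secondary alkyl tosylates, turning the cis sulfonate into the trans-1,3-diaryl compound.

**Step 6**
Reactants: 11 trans-1,3-bis(3,4-dimethoxyphenyl)cyclobutane
Product: 12 trans-1,3-bis(2-bromo-4,5-dimethoxyphenyl)cyclobutane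
Conditions: NBS (2.1 equiv), MeCN, 0 °C to rt, dark
Reagents that add atoms: N-bromosuccinimide (NBS), O=C1CCC(=O)N1Br
Why: Electrophilic aromatic bromination of a 4-alkylveratrole ring goes to the position para to one methoxy group and ortho to the alkyl group, so each ring should take up one bromine next to the cyclobutyl substituent.

**Step 7**
Reactants: 12 trans-1,3-bis(2-bromo-4,5-dimethoxyphenyl)cyclobutane; 13 carbon monoxide; 14 benzyl alcohol
Product: 16 dibenzyl 2,4-bis(3,4-dimethoxyphenyl)cyclobutane-1,3-dicarboxylate (alpha-truxillate arrangement), via monoester monobromide 15 (not isolated)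
Conditions: Pd(OAc)2 (10 mol %), PCy3·HBF4 (20 mol %), CsOPiv (cesium pivalate, 3 equiv), BnOH (6 equiv), CO (1 atm), mesitylene, 120 °C
Reagents that add atoms: carbon monoxide (second molecule), [C-]#[O+]; benzyl alcohol (second molecule), OCc1ccccc1
Why: Proposed new method: zerovalent palladium inserts into an aryl–bromine bond, pivalate-assisted concerted metalation–deprotonation cleaves the methylene C–H bond on C2 (or the equivalent C4) that lies on the same ring face as this aryl group through a five-membered palladacycle, and protonation of the aryl–palladium bond by pivalic acid completes the 1,4-shift to a cyclobutylpalladium species that inserts CO and is cleaved by benzyl alcohol; the same sequence at the second aryl bromide converts mono-ester 15 into 16, so that two molecules each of 13 and 14 are consumed, one per new C–C(=O) bond. The closest known reaction type is the carbonylative C(sp3)–H activation of aryl bromides with 1,4-palladium shift and trapping as esters or amides, known for primary C–H bonds of ortho substituents, together with the intramolecular functionalisation of strained-ring methylene C–H bonds by the same metalation mechanism; new here are a secondary ring C–H bond as the end point of the shift and two such events in one molecule. No ring closes: C–C reductive elimination from the palladacycle would give a benzocyclobutene fused to the cyclobutane (a bicyclo[2.2.0]hexane, disfavoured by strain) and beta-hydride elimination would give a cyclobutene, so protonation, CO insertion and alcoholysis should prevail. Each new stereocentre (C2, C4) is set by the cis geometry of the palladacycle, because an aryl group reaches only hydrogens on its own face and CO insertion retains configuration, so each ester ends cis to the aryl group that delivered the palladium. Because the aryl groups on C1 and C3 are trans, the second aryl ring finds on its face only the remaining methylene hydrogen on C4 and the methine hydrogen on C2 beside the first ester, which is the more hindered site and should be passed over, so the two esters end trans to each other. The step also needs C–H cleavage to outrun direct carbonylation of the aryl–palladium bond, which 1 atm of CO, the bulky electron-rich PCy3 and excess pivalate should secure.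

**Step 8**
Reactants: 16 dibenzyl 2,4-bis(3,4-dimethoxyphenyl)cyclobutane-1,3-dicarboxylate
Product: 17 2,4-bis(3,4-dimethoxyphenyl)cyclobutane-1,3-dicarboxylic acid (alpha-truxillic arrangement)
Conditions: H2 (1 atm), 10% Pd/C, EtOAc–MeOH, rt
Reagents that add atoms: none
Why: Catalytic hydrogenolysis of the benzyl esters cleaves the benzylic C–O bonds under neutral conditions, so the epimerisable carbons next to the carbonyl groups never meet base and the ring and aryl ethers stay intact.

**Step 9**
Reactants: 17 2,4-bis(3,4-dimethoxyphenyl)cyclobutane-1,3-dicarboxylic acid
Product: 18 2,4-bis(3,4-dimethoxyphenyl)cyclobutane-1,3-dicarbonyl dichloride (same arrangement, used crude)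
Conditions: (COCl)2, DMF (cat.), CH2Cl2, 0 °C to rt; evaporation
Reagents that add atoms: oxalyl chloride, O=C(Cl)C(=O)Cl
Why: Acid chloride formation with oxalyl chloride and catalytic DMF (Vilsmeier-type activation) needs no base, so no ketene should form and the configuration next to the carbonyl groups is kept.

**Step 10**
Reactants: 18 2,4-bis(3,4-dimethoxyphenyl)cyclobutane-1,3-dicarbonyl dichloride; 19 5,6-dihydropyridin-2(1H)-one
Product: 21 1,1'-[2,4-bis(3,4-dimethoxyphenyl)cyclobutane-1,3-dicarbonyl]bis(5,6-dihydropyridin-2(1H)-one) (alpha-truxillic arrangement), via lithium lactamate 20 (not isolated)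
Conditions: 19 (2.1 equiv), n-BuLi (1 equiv per 19), THF, −78 °C; then 18, THF, −78 to −40 °C; aq. NH4Cl
Reagents that add atoms: 5,6-dihydropyridin-2(1H)-one (second molecule), O=C1C=CCCN1
Why: N-Acylation of the lithium lactamate by the acid chloride (imide formation, the usual way to N-acyl dihydropyridinones) is fast at −78 °C at both acid chloride groups, and the absence of excess base at low temperature should prevent epimerisation and conjugate addition.

**Compound list**

1 | 3,4-dimethoxystyrene | C=Cc1ccc(OC)c(OC)c1 | starting material
2 | trichloroacetyl chloride | O=C(Cl)C(Cl)(Cl)Cl | starting material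
3 | dichloroketene | O=C=C(Cl)Cl | intermediate
4 | 2,2-dichloro-3-(3,4-dimethoxyphenyl)cyclobutan-1-one (racemic) | COc1ccc(C2CC(=O)C2(Cl)Cl)cc1OC | intermediate
5 | 3-(3,4-dimethoxyphenyl)cyclobutan-1-one | COc1ccc(C2CC(=O)C2)cc1OC | intermediate
6 | cis-3-(3,4-dimethoxyphenyl)cyclobutan-1-ol | COc1ccc([C@H]2C[C@@H](O)C2)cc1OC | intermediate
7 | cis-3-(3,4-dimethoxyphenyl)cyclobutyl 4-methylbenzenesulfonate | COc1ccc([C@H]2C[C@@H](OS(=O)(=O)c3ccc(C)cc3)C2)cc1OC | intermediate
8 | 4-bromo-1,2-dimethoxybenzene | COc1ccc(Br)cc1OC | starting material
9 | (3,4-dimethoxyphenyl)lithium | [Li]c1ccc(OC)c(OC)c1 | intermediate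
10 | lithium bis(3,4-dimethoxyphenyl)cuprate | [Li+].COc1ccc([Cu-]c2ccc(OC)c(OC)c2)cc1OC | intermediate
11 | trans-1,3-bis(3,4-dimethoxyphenyl)cyclobutane | COc1ccc([C@H]2C[C@H](c3ccc(OC)c(OC)c3)C2)cc1OC | intermediate
12 | trans-1,3-bis(2-bromo-4,5-dimethoxyphenyl)cyclobutane | COc1cc(Br)c([C@H]2C[C@H](c3cc(OC)c(OC)cc3Br)C2)cc1OC | intermediate
13 | carbon monoxide | [C-]#[O+] | starting material
14 | benzyl alcohol | OCc1ccccc1 | starting material
15 | benzyl 2-(2-bromo-4,5-dimethoxyphenyl)-4-(3,4-dimethoxyphenyl)cyclobutane-1-carboxylate (ester cis to the 3,4-dimethoxyphenyl group and trans to the bromoaryl group, aryl groups trans; racemic) | COc1cc(Br)c([C@H]2[C@H](C(=O)OCc3ccccc3)[C@H](c3ccc(OC)c(OC)c3)C2)cc1OC | intermediate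
16 | dibenzyl 2,4-bis(3,4-dimethoxyphenyl)cyclobutane-1,3-dicarboxylate (alpha-truxillate arrangement) | COc1ccc([C@H]2[C@H](C(=O)OCc3ccccc3)[C@H](c3ccc(OC)c(OC)c3)[C@H]2C(=O)OCc2ccccc2)cc1OC | intermediate
17 | 2,4-bis(3,4-dimethoxyphenyl)cyclobutane-1,3-dicarboxylic acid (alpha-truxillic arrangement) | COc1ccc([C@H]2[C@H](C(=O)O)[C@H](c3ccc(OC)c(OC)c3)[C@H]2C(=O)O)cc1OC | intermediate
18 | 2,4-bis(3,4-dimethoxyphenyl)cyclobutane-1,3-dicarbonyl dichloride (same arrangement) | COc1ccc([C@H]2[C@H](C(=O)Cl)[C@H](c3ccc(OC)c(OC)c3)[C@H]2C(=O)Cl)cc1OC | intermediate
19 | 5,6-dihydropyridin-2(1H)-one | O=C1C=CCCN1 | starting material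
20 | lithium salt of 5,6-dihydropyridin-2(1H)-one (N-lithiated) | [Li]N1CCC=CC1=O | intermediate
21 | 1,1'-[2,4-bis(3,4-dimethoxyphenyl)cyclobutane-1,3-dicarbonyl]bis(5,6-dihydropyridin-2(1H)-one) (alpha-truxillic arrangement) | COc1ccc([C@H]2[C@H](C(=O)N3CCC=CC3=O)[C@H](c3ccc(OC)c(OC)c3)[C@H]2C(=O)N2CCC=CC2=O)cc1OC | target

Total step count: 10. Longest linear sequence: 10 steps (from 1 to 21).

**Steps most likely to fail**

Step 7 (new method). Carbon monoxide may insert into the aryl–palladium bond before the C–H bond is cleaved, giving an aryl ester. It may also insert at the palladacycle stage before the shift is complete, which would close a cyclobutane-fused indanone. The cyclobutylpalladium species may lose the syn hydrogen on the neighbouring aryl-bearing carbon toward an arylcyclobutene. The second palladation may attack the more acidic methine C–H next to the first ester instead of the remaining methylene C–H, or the second carbonylation may stall at the mono-ester. The fallback uses known chemistry and sets out from 8. A Heck reaction with acrylic acid (Pd(OAc)2, P(o-tol)3, Et3N, DMF, 100 °C) should give (E)-3,4-dimethoxycinnamic acid F1. Irradiation of its crystals in the head-to-tail packed form (λ > 300 nm, solid state) should bring about the topochemical [2+2] photodimerisation to the alpha-truxillic diacid. The route is rejoined at 17, and in this variant the ring and all four stereocentres arise in the photochemical step.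

Step 5. Substitution at the four-membered ring may be slow, so that the cuprate decomposes or homocouples first, and ionisation of the sulfonate may lead to ring-opened or rearranged products instead of clean inversion. The fallback sets out from 6. Appel bromination (CBr4, PPh3, CH2Cl2, 0 °C) should give trans-3-(3,4-dimethoxyphenyl)cyclobutyl bromide F2. Nickel-catalysed Suzuki coupling of this secondary bromide with commercial (3,4-dimethoxyphenyl)boronic acid (NiI2, trans-2-aminocyclohexanol, NaHMDS, i-PrOH, 60 °C) runs through the 3-arylcyclobutyl radical. Nickel should capture this radical mainly on the face away from the 3-aryl group, though that preference is not assured, and the cis isomer would be removed by crystallisation. The route is rejoined at 11.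

Step 10. The basic lactamate may enolise the acid chloride (ketene formation) or the imide product and so scramble the configuration next to the carbonyl groups, and the second acylation may lag behind the first. The fallback sets out from 18 and builds the lactam rings on the amide nitrogen instead of acylating a preformed lactam. Acylation of but-3-en-1-amine (Et3N, CH2Cl2, 0 °C) should give N1,N3-di(but-3-en-1-yl)-2,4-bis(3,4-dimethoxyphenyl)cyclobutane-1,3-dicarboxamide F3. Deprotonation of the amide N–H groups (LiHMDS, THF, −78 °C) and reaction with acryloyl chloride should give N1,N3-diacryloyl-N1,N3-di(but-3-en-1-yl)-2,4-bis(3,4-dimethoxyphenyl)cyclobutane-1,3-dicarboxamide F4. Double ring-closing metathesis (second-generation Grubbs catalyst, CH2Cl2, 40 °C) should close both dihydropyridinone rings and arrive at 21.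

**Further compounds**

F1 | step 7 | (E)-3,4-dimethoxycinnamic acid | COc1ccc(/C=C/C(=O)O)cc1OC
F2 | step 5 | trans-3-(3,4-dimethoxyphenyl)cyclobutyl bromide | COc1ccc([C@H]2C[C@H](Br)C2)cc1OC
F3 | step 10 | N1,N3-di(but-3-en-1-yl)-2,4-bis(3,4-dimethoxyphenyl)cyclobutane-1,3-dicarboxamide (alpha-truxillic arrangement) | COc1ccc([C@H]2[C@H](C(=O)NCCC=C)[C@H](c3ccc(OC)c(OC)c3)[C@H]2C(=O)NCCC=C)cc1OC
F4 | step 10 | N1,N3-diacryloyl-N1,N3-di(but-3-en-1-yl)-2,4-bis(3,4-dimethoxyphenyl)cyclobutane-1,3-dicarboxamide (alpha-truxillic arrangement) | COc1ccc([C@H]2[C@H](C(=O)N(CCC=C)C(=O)C=C)[C@H](c3ccc(OC)c(OC)c3)[C@H]2C(=O)N(CCC=C)C(=O)C=C)cc1OC
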